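**Plan**

- Retrosynthetic cuts, in order: the C15–O oleate ester, C8=C17 (methylenation of a C8 ketone), C12–C13 (B-alkyl Suzuki coupling), C9–C10 together with ring B (lactone ring contraction), C6–C7 (vinylogous aldol), C5–C6 (formylation) and the two ring-A methyl bonds.
- Enabling feature: quaternary C10 and its neighbour C9, whose substituent C11 can be a carboxyl carbon, become the termini of the array C9=C11–O–C6–C5=C10 once C11 is the carbonyl of a δ-lactone whose ring oxygen sits on C6 of a ring-A cyclohexenyl carbinol.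
- Forward: ring A (from methyl 2-oxocyclohexane-1-carboxylate) → enal → aldol and δ-lactone → Ireland–Claisen contraction closes ring B → trans-decalin → side chain joined at C12–C13 → C8 methylene → oleate.
- Stereochemistry: C4 from an auxiliary-controlled methylation; C6 (Ti–BINOL aldol) is transferred to C10 in the [3,3] shift; C5 from HAT reduction; C9 leaves the boat transition state epimeric and is corrected by equilibration next to the C8 ketone; 13E from the enol triflate geometry; the 9Z alkene comes with oleic acid.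

Key step: step 9

Remark: labdane numbering (C1–C20) is used for all intermediates; α/β mean the face opposite to/shared with the C20 methyl, and "9-epi" means 9β-H (C11 α).
Design remark: C8 is carried as an equatorial silyl ether, not a ketal, so that no C8 substituent points at the C20 methyl in the boat and the lactone enolate has no good β-leaving group. The boat necessarily places C11 trans to C20, so C9 is inverted at the C8-ketone stage (step 17).
Assumption: the chiral-enamine methylation (step 2) and the Ti–BINOL aldol (step 6) are taken to show their usual facial sense; if either proved opposite, D-valinate or (R)-BINOL would be used without other change.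

**Route**

Step 1
Reactants: 1 methyl 2-oxocyclohexane-1-carboxylate; 2 tert-butyl L-valinate
Product: 3 methyl 2-{[(2S)-1-tert-butoxy-3-methyl-1-oxobutan-2-yl]amino}cyclohex-1-ene-1-carboxylate
Conditions: TsOH (cat.), toluene, reflux, Dean–Stark
Reagents that add atoms: none
Why: Acid-catalysed condensation of the ketone with the primary amine (enamine formation) is driven by water removal and gives the hydrogen-bonded vinylogous carbamate without creating a ring stereocentre.

Step 2
Reactants: 3 methyl 2-{[(2S)-1-tert-butoxy-3-methyl-1-oxobutan-2-yl]amino}cyclohex-1-ene-1-carboxylate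
Product: 5 methyl (1S)-1-methyl-2-oxocyclohexane-1-carboxylate, via C-methylated imine 4 (not isolated)
Conditions: LDA, toluene, HMPA (1 equiv), −78 °C; MeI, −78 → −40 °C; then 1 M HCl, rt
Reagents that add atoms: iodomethane, CI
Why: Alkylation of a chiral lithiated enamine: the aza-enolate is a rigid N,O-lithium chelate in which the valinate isopropyl group screens one face, so iodomethane should create the C4 quaternary centre as (S), and hydrolysis of imine 4 releases the ketone and the auxiliary.

Step 3
Reactants: 5 methyl (1S)-1-methyl-2-oxocyclohexane-1-carboxylate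
Product: 6 methyl (1S,3RS)-1,3-dimethyl-2-oxocyclohexane-1-carboxylate
Conditions: LDA, THF, −78 °C; MeI, −78 → 0 °C
Reagents that add atoms: iodomethane, CI
Why: Kinetic enolisation can only occur toward C10 because C4 is quaternary, and enolate alkylation installs C20; the new centre is left as a mixture since it becomes sp2 in step 4.

Step 4
Reactants: 6 methyl (1S,3RS)-1,3-dimethyl-2-oxocyclohexane-1-carboxylate
Product: 7 methyl (1S)-1,3-dimethyl-2-(trifluoromethanesulfonyloxy)cyclohex-2-ene-1-carboxylate
Conditions: KHMDS, THF, −78 → 0 °C; PhNTf2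
Reagents that add atoms: N-phenylbis(trifluoromethanesulfonimide), O=S(=O)(N(c1ccccc1)S(=O)(=O)C(F)(F)F)C(F)(F)F
Why: Deprotonation of the single remaining α-hydrogen and O-sulfonylation of the tetrasubstituted enolate (enol triflate formation) fix the C5=C10 double bond.

Step 5
Reactants: 7 methyl (1S)-1,3-dimethyl-2-(trifluoromethanesulfonyloxy)cyclohex-2-ene-1-carboxylate
Product: 8 methyl (1S)-2-formyl-1,3-dimethylcyclohex-2-ene-1-carboxylate
Conditions: Pd(OAc)2 (5 mol %), dppp, CO (1 atm), Et3SiH, Et3N, DMF, 70 °C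
Reagents that add atoms: carbon monoxide, [C-]#[O+]
Why: Palladium-catalysed reductive carbonylation (formylation) of the vinyl triflate, by oxidative addition, CO insertion and hydride transfer from the silane, should give the C6 aldehyde and leave the ester untouched.

Step 6
Reactants: 8 methyl (1S)-2-formyl-1,3-dimethylcyclohex-2-ene-1-carboxylate; 9 1-methoxy-1,3-bis(trimethylsilyloxy)buta-1,3-diene (Chan's diene)
Product: 11 methyl (5S)-5-hydroxy-5-[(6S)-6-(methoxycarbonyl)-2,6-dimethylcyclohex-1-en-1-yl]-3-oxopentanoate, via bis-silylated aldol adduct 10 (not isolated)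
Conditions: Ti(Oi-Pr)4/(S)-BINOL (20 mol %), 4 Å MS, THF, −78 → −20 °C; then PPTS, MeOH, 0 °C
Reagents that add atoms: none
Why: Catalytic enantioselective vinylogous Mukaiyama aldol addition through the γ-carbon of the bis-silyl dienolate, in which the Ti–(S)-BINOL complex should direct attack to the Si face of the aldehyde and so set C6 as (S) under catalyst control, the C4 centre being remote.

Step 7
Reactants: 11 methyl (5S)-5-hydroxy-5-[(6S)-6-(methoxycarbonyl)-2,6-dimethylcyclohex-1-en-1-yl]-3-oxopentanoate
Product: 13 methyl (1S)-2-[(2S,4R)-4-hydroxy-6-oxooxan-2-yl]-1,3-dimethylcyclohex-2-ene-1-carboxylate, via syn-diol ester 12 (not isolated)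
Conditions: Et2BOMe, NaBH4, THF/MeOH (4:1), −78 °C; AcOH, MeOH co-evaporation; then PPTS (cat.), toluene, 60 °C
Reagents that add atoms: none
Why: Narasaka–Prasad reduction, in which external hydride attacks the boron chelate of the β-hydroxy ketone, should give the syn-1,3-diol (temporary C8 centre, R), and acid-catalysed lactonisation onto the unhindered C11 ester then places C8–O trans to the C6 substituent on the δ-lactone while the neopentyl C19 ester is too hindered to compete.

Step 8
Reactants: 13 methyl (1S)-2-[(2S,4R)-4-hydroxy-6-oxooxan-2-yl]-1,3-dimethylcyclohex-2-ene-1-carboxylate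
Product: 14 methyl (1S)-2-[(2S,4R)-4-(tert-butyldimethylsilyloxy)-6-oxooxan-2-yl]-1,3-dimethylcyclohex-2-ene-1-carboxylate
Conditions: TBSCl, imidazole, DMF, rt
Reagents that add atoms: tert-butyldimethylsilyl chloride, CC(C)(C)[Si](C)(C)Cl
Why: Silylation of the secondary alcohol masks C8–OH as an ether that tolerates enolisation of the lactone and every later step up to step 16.

Step 9
Reactants: 14 methyl (1S)-2-[(2S,4R)-4-(tert-butyldimethylsilyloxy)-6-oxooxan-2-yl]-1,3-dimethylcyclohex-2-ene-1-carboxylate
Product: 17 8α-(tert-butyldimethylsilyloxy)-19-methoxy-19-oxo-9-epi-12,13,14,15,16,17-hexanorlabd-5-en-11-oic acid, via silyl ketene acetal 15 (not isolated), via trimethylsilyl ester 16 (not isolated)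
Conditions: TMSCl/Et3N, then LDA, THF, −78 °C → rt; toluene, 100 °C; then H2O/THF, pH 4
Reagents that add atoms: none
Why: In situ silylation of the lactone enolate gives the endocyclic ketene acetal 15 before the β-silyloxy enolate can eliminate, and heating then drives a concerted, suprafacial [3,3]-sigmatropic shift of the array C9=C11–O–C6–C5=C10 to silyl ester 16, which water cleaves to the acid. The closest known reaction is the Ireland–Claisen rearrangement in its ring-contracting form on 6-alkenyl δ-lactones; a tetrasubstituted alkene terminus that becomes a quaternary carbon lies at the demanding end of that class. Ring B (C5–C6–C7–C8–C9–C10) closes as C9 bonds to C10 across the lactone through a bicyclo[2.2.2]-like boat, the only geometry the six-membered tether allows, while the C6–O bond breaks and the alkene moves to C5=C6. C10 is controlled by chirality transfer from C6: only the rotamer with C7 turned toward C10 can react, so C9 arrives on the face from which oxygen departs, the α-face anti to the C4 ester, and C20 ends β. C9 is controlled by the ring-locked ketene acetal geometry in the boat, which puts C11 trans to C20 (9α-CO2H, 9-epi); this is accepted because C9 is reset next to the C8 ketone in step 17. The step needs the pericyclic path to outrun β-elimination and ionisation of the allylic C6–O bond, which the amine-buffered aprotic medium and the 4,6-trans lactone should secure, the latter by keeping the C8 silyloxy group equatorial and away from the C20 methyl that the boat forces inward.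

Step 10
Reactants: 17 8α-(tert-butyldimethylsilyloxy)-19-methoxy-19-oxo-9-epi-12,13,14,15,16,17-hexanorlabd-5-en-11-oic acid
Product: 18 methyl 8α-(tert-butyldimethylsilyloxy)-11-hydroxy-9-epi-12,13,14,15,16,17-hexanorlabd-5-en-19-oate
Conditions: BH3·THF, THF, 0 °C → rt; MeOH
Reagents that add atoms: none
Why: Chemoselective borane reduction: the carboxylic acid reacts through its acyloxyborane far faster than the methyl ester, the silyl ether or the hindered trisubstituted alkene.

Step 11
Reactants: 18 methyl 8α-(tert-butyldimethylsilyloxy)-11-hydroxy-9-epi-12,13,14,15,16,17-hexanorlabd-5-en-19-oate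
Product: 19 methyl 8α-(tert-butyldimethylsilyloxy)-11-hydroxy-9-epi-12,13,14,15,16,17-hexanorlabdan-19-oate
Conditions: Mn(dpm)3 (10 mol %), PhSiH3, t-BuOOH, i-PrOH, rt
Reagents that add atoms: none
Why: Mn-catalysed hydrogen-atom-transfer hydrogenation: H• adds to C6 and the tertiary C5 radical should take hydrogen on the α-face, away from the axial C20 methyl and C19 ester, giving the thermodynamically favoured trans-decalin (5α-H).

Step 12
Reactants: 19 methyl 8α-(tert-butyldimethylsilyloxy)-11-hydroxy-9-epi-12,13,14,15,16,17-hexanorlabdan-19-oate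
Product: 20 methyl 8α-(tert-butyldimethylsilyloxy)-11-oxo-9-epi-12,13,14,15,16,17-hexanorlabdan-19-oate
Conditions: Dess–Martin periodinane, NaHCO3, CH2Cl2, 0 °C → rt
Reagents that add atoms: none
Why: Dess–Martin oxidation of the primary alcohol under buffered, non-enolising conditions should give the aldehyde without β-elimination of the silyloxy group.

Step 13
Reactants: 20 methyl 8α-(tert-butyldimethylsilyloxy)-11-oxo-9-epi-12,13,14,15,16,17-hexanorlabdan-19-oate
Product: 21 methyl 8α-(tert-butyldimethylsilyloxy)-9-epi-13,14,15,16,17-pentanorlabd-11-en-19-oate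
Conditions: Ph3PCH3Br, KHMDS, THF, 0 °C; then 20, −78 → 0 °C
Reagents that add atoms: methyltriphenylphosphonium bromide, C[P+](c1ccccc1)(c1ccccc1)c1ccccc1.[Br-]
Why: Wittig methylenation of the aldehyde with the non-stabilised ylide adds C12; any C9 epimerisation would be harmless because C9 is reset in step 17.

Step 14
Reactants: 22 methyl acetoacetate
Product: 23 methyl (2E)-3-(trifluoromethanesulfonyloxy)but-2-enoate
Conditions: Tf2O, aq. Me4NOH, hexanes, 5 °C
Reagents that add atoms: trifluoromethanesulfonic anhydride, O=S(=O)(OS(=O)(=O)C(F)(F)F)C(F)(F)F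
Why: Stereoselective enol triflate formation from the β-keto ester: with a non-chelating tetraalkylammonium counter-ion the (E)-enol triflate should form, and its geometry fixes the later C13=C14 bond.

Step 15
Reactants: 21 methyl 8α-(tert-butyldimethylsilyloxy)-9-epi-13,14,15,16,17-pentanorlabd-11-en-19-oate; 23 methyl (2E)-3-(trifluoromethanesulfonyloxy)but-2-enoate
Product: 25 dimethyl (13E)-8α-(tert-butyldimethylsilyloxy)-9-epi-17-norlabd-13-ene-15,19-dioate, via B-alkyl borane 24 (not isolated)
Conditions: 9-BBN, THF, rt → 50 °C; then 23, PdCl2(dppf) (5 mol %), AsPh3, aq. K3PO4, DMF, rt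
Reagents that add atoms: none
Why: Anti-Markovnikov hydroboration of the vinyl group followed by B-alkyl Suzuki–Miyaura coupling joins C12 to C13 with retention of the triflate geometry, so the enoate should be 13E.

Step 16
Reactants: 25 dimethyl (13E)-8α-(tert-butyldimethylsilyloxy)-9-epi-17-norlabd-13-ene-15,19-dioate
Product: 26 dimethyl (13E)-8α-hydroxy-9-epi-17-norlabd-13-ene-15,19-dioate
Conditions: TBAF, THF, rt → 45 °C
Reagents that add atoms: none
Why: Fluoride-mediated cleavage of the silyl ether frees the C8 alcohol while both methyl esters stay intact.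

Step 17
Reactants: 26 dimethyl (13E)-8α-hydroxy-9-epi-17-norlabd-13-ene-15,19-dioate
Product: 28 dimethyl (13E)-8-oxo-17-norlabd-13-ene-15,19-dioate, via 9-epi ketone 27 (not isolated)
Conditions: Dess–Martin periodinane, NaHCO3, CH2Cl2, rt; then NaOMe (0.2 equiv), MeOH, rt
Reagents that add atoms: none
Why: Dess–Martin oxidation gives the C8 ketone and methoxide-catalysed enolisation then equilibrates C9 to the equatorial 9β side chain (9α-H), the natural configuration, which is favoured thermodynamically and by axial protonation anti to the C20 methyl.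

Step 18
Reactants: 28 dimethyl (13E)-8-oxo-17-norlabd-13-ene-15,19-dioate
Product: 29 dimethyl (13E)-labda-8(17),13-diene-15,19-dioate
Conditions: Zn, CH2Br2, TiCl4, THF/CH2Cl2, 0 °C → rt
Reagents that add atoms: dibromomethane, BrCBr
Why: Takai–Lombardo methylenation converts the hindered, enolisable ketone into the exocyclic methylene under non-basic conditions that tolerate both esters and leave C9 undisturbed.

Step 19
Reactants: 29 dimethyl (13E)-labda-8(17),13-diene-15,19-dioate
Product: 30 methyl (13E)-15-hydroxylabda-8(17),13-dien-19-oate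
Conditions: DIBAL-H (2.2 equiv), CH2Cl2, −78 °C; Rochelle salt
Reagents that add atoms: none
Why: DIBAL-H 1,2-reduction should take the unhindered conjugated C15 ester to the allylic alcohol at −78 °C while the axial neopentyl C19 ester is too hindered to react.

Step 20
Reactants: 30 methyl (13E)-15-hydroxylabda-8(17),13-dien-19-oate
Product: 31 (13E)-15-hydroxylabda-8(17),13-dien-19-oic acid
Conditions: NaSEt, DMF, 90 °C; then cold 0.5 M HCl to pH 4
Reagents that add atoms: none
Why: Nucleophilic (SN2) ester dealkylation by thiolate cleaves the O–CH3 bond and so bypasses the congested acyl carbon; the alkenes and the allylic alkoxide are inert to thiolate.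

Step 21
Reactants: 31 (13E)-15-hydroxylabda-8(17),13-dien-19-oic acid; 32 oleic acid
Product: 34 (13E)-15-[(9Z)-octadec-9-enoyloxy]labda-8(17),13-dien-19-oic acid, via oleoyl chloride 33 (not isolated)
Conditions: 32, (COCl)2, DMF (cat.), CH2Cl2, 0 °C → rt, evaporate; then 31, pyridine, DMAP (cat.), CH2Cl2, 0 °C; aq. NaHCO3/THF
Reagents that add atoms: none
Why: DMAP-catalysed acylation of the primary allylic alcohol by the acid chloride; the hindered tertiary C19 acid can at most form a labile mixed anhydride that passes oleoyl on to the alcohol or is hydrolysed on work-up, and the (Z)-alkene of the acyl chain is untouched.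

**Compound list**

1 | methyl 2-oxocyclohexane-1-carboxylate | COC(=O)C1CCCCC1=O | starting material
2 | tert-butyl L-valinate | CC(C)[C@H](N)C(=O)OC(C)(C)C | starting material
3 | methyl 2-{[(2S)-1-tert-butoxy-3-methyl-1-oxobutan-2-yl]amino}cyclohex-1-ene-1-carboxylate | COC(=O)C1=C(N[C@@H](C(C)C)C(=O)OC(C)(C)C)CCCC1 | intermediate
4 | methyl (1S)-2-{[(2S)-1-tert-butoxy-3-methyl-1-oxobutan-2-yl]imino}-1-methylcyclohexane-1-carboxylate (C-methylated imine) | COC(=O)[C@@]1(C)CCCCC1=N[C@@H](C(C)C)C(=O)OC(C)(C)C | intermediate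
5 | methyl (1S)-1-methyl-2-oxocyclohexane-1-carboxylate | COC(=O)[C@@]1(C)CCCCC1=O | intermediate
6 | methyl (1S,3RS)-1,3-dimethyl-2-oxocyclohexane-1-carboxylate | COC(=O)[C@@]1(C)CCCC(C)C1=O | intermediate
7 | methyl (1S)-1,3-dimethyl-2-(trifluoromethanesulfonyloxy)cyclohex-2-ene-1-carboxylate | COC(=O)[C@@]1(C)CCCC(C)=C1OS(=O)(=O)C(F)(F)F | intermediate
8 | methyl (1S)-2-formyl-1,3-dimethylcyclohex-2-ene-1-carboxylate | COC(=O)[C@@]1(C)CCCC(C)=C1C=O | intermediate
9 | 1-methoxy-1,3-bis(trimethylsilyloxy)buta-1,3-diene (Chan's diene) | COC(O[Si](C)(C)C)=CC(=C)O[Si](C)(C)C | starting material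
10 | (5S)-1-methoxy-5-[(6S)-6-(methoxycarbonyl)-2,6-dimethylcyclohex-1-en-1-yl]-1,5-bis(trimethylsilyloxy)pent-1-en-3-one (bis-silylated aldol adduct) | COC(O[Si](C)(C)C)=CC(=O)C[C@H](O[Si](C)(C)C)C1=C(C)CCC[C@]1(C)C(=O)OC | intermediate
11 | methyl (5S)-5-hydroxy-5-[(6S)-6-(methoxycarbonyl)-2,6-dimethylcyclohex-1-en-1-yl]-3-oxopentanoate | COC(=O)CC(=O)C[C@H](O)C1=C(C)CCC[C@]1(C)C(=O)OC | intermediate
12 | methyl (3R,5S)-3,5-dihydroxy-5-[(6S)-6-(methoxycarbonyl)-2,6-dimethylcyclohex-1-en-1-yl]pentanoate (syn-diol ester) | COC(=O)C[C@H](O)C[C@H](O)C1=C(C)CCC[C@]1(C)C(=O)OC | intermediate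
13 | methyl (1S)-2-[(2S,4R)-4-hydroxy-6-oxooxan-2-yl]-1,3-dimethylcyclohex-2-ene-1-carboxylate (4,6-trans lactone) | CC1=C([C@@H]2C[C@@H](O)CC(=O)O2)[C@@](C)(C(=O)OC)CCC1 | intermediate
14 | methyl (1S)-2-[(2S,4R)-4-(tert-butyldimethylsilyloxy)-6-oxooxan-2-yl]-1,3-dimethylcyclohex-2-ene-1-carboxylate | CC1=C([C@@H]2C[C@@H](O[Si](C)(C)C(C)(C)C)CC(=O)O2)[C@@](C)(C(=O)OC)CCC1 | intermediate
15 | methyl (1S)-2-[(2S,4R)-4-(tert-butyldimethylsilyloxy)-6-(trimethylsilyloxy)-3,4-dihydro-2H-pyran-2-yl]-1,3-dimethylcyclohex-2-ene-1-carboxylate (silyl ketene acetal) | CC1=C([C@@H]2C[C@@H](O[Si](C)(C)C(C)(C)C)C=C(O[Si](C)(C)C)O2)[C@@](C)(C(=O)OC)CCC1 | intermediate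
16 | trimethylsilyl ester of acid 17 | C[Si](C)(C)OC(=O)[C@@H]1[C@H](O[Si](C)(C)C(C)(C)C)CC=C2[C@]1(C)CCC[C@]2(C)C(=O)OC | intermediate
17 | 8α-(tert-butyldimethylsilyloxy)-19-methoxy-19-oxo-9-epi-12,13,14,15,16,17-hexanorlabd-5-en-11-oic acid; (1S,2R,5S,8aR)-2-(tert-butyldimethylsilyloxy)-5-(methoxycarbonyl)-5,8a-dimethyl-1,2,3,5,6,7,8,8a-octahydronaphthalene-1-carboxylic acid | OC(=O)[C@@H]1[C@H](O[Si](C)(C)C(C)(C)C)CC=C2[C@]1(C)CCC[C@]2(C)C(=O)OC | intermediate
18 | methyl 8α-(tert-butyldimethylsilyloxy)-11-hydroxy-9-epi-12,13,14,15,16,17-hexanorlabd-5-en-19-oate | OC[C@@H]1[C@H](O[Si](C)(C)C(C)(C)C)CC=C2[C@]1(C)CCC[C@]2(C)C(=O)OC | intermediate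
19 | methyl 8α-(tert-butyldimethylsilyloxy)-11-hydroxy-9-epi-12,13,14,15,16,17-hexanorlabdan-19-oate (5α-H, trans-decalin) | OC[C@@H]1[C@H](O[Si](C)(C)C(C)(C)C)CC[C@@H]2[C@]1(C)CCC[C@]2(C)C(=O)OC | intermediate
20 | methyl 8α-(tert-butyldimethylsilyloxy)-11-oxo-9-epi-12,13,14,15,16,17-hexanorlabdan-19-oate | O=C[C@@H]1[C@H](O[Si](C)(C)C(C)(C)C)CC[C@@H]2[C@]1(C)CCC[C@]2(C)C(=O)OC | intermediate
21 | methyl 8α-(tert-butyldimethylsilyloxy)-9-epi-13,14,15,16,17-pentanorlabd-11-en-19-oate (9α-vinyl) | C=C[C@@H]1[C@H](O[Si](C)(C)C(C)(C)C)CC[C@@H]2[C@]1(C)CCC[C@]2(C)C(=O)OC | intermediate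
22 | methyl acetoacetate | COC(=O)CC(C)=O | starting material
23 | methyl (2E)-3-(trifluoromethanesulfonyloxy)but-2-enoate | C/C(OS(=O)(=O)C(F)(F)F)=C\C(=O)OC | intermediate
24 | methyl 12-(9-borabicyclo[3.3.1]nonan-9-yl)-8α-(tert-butyldimethylsilyloxy)-9-epi-13,14,15,16,17-pentanorlabdan-19-oate (B-alkyl borane) | C(C[C@@H]1[C@H](O[Si](C)(C)C(C)(C)C)CC[C@@H]2[C@]1(C)CCC[C@]2(C)C(=O)OC)B3C4CCCC3CCC4 | intermediate
25 | dimethyl (13E)-8α-(tert-butyldimethylsilyloxy)-9-epi-17-norlabd-13-ene-15,19-dioate | COC(=O)/C=C(\C)CC[C@@H]1[C@H](O[Si](C)(C)C(C)(C)C)CC[C@@H]2[C@]1(C)CCC[C@]2(C)C(=O)OC | intermediate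
26 | dimethyl (13E)-8α-hydroxy-9-epi-17-norlabd-13-ene-15,19-dioate | COC(=O)/C=C(\C)CC[C@@H]1[C@H](O)CC[C@@H]2[C@]1(C)CCC[C@]2(C)C(=O)OC | intermediate
27 | dimethyl (13E)-8-oxo-9-epi-17-norlabd-13-ene-15,19-dioate (9-epi ketone) | COC(=O)/C=C(\C)CC[C@@H]1C(=O)CC[C@@H]2[C@]1(C)CCC[C@]2(C)C(=O)OC | intermediate
28 | dimethyl (13E)-8-oxo-17-norlabd-13-ene-15,19-dioate (9α-H, natural C9) | COC(=O)/C=C(\C)CC[C@H]1C(=O)CC[C@@H]2[C@]1(C)CCC[C@]2(C)C(=O)OC | intermediate
29 | dimethyl (13E)-labda-8(17),13-diene-15,19-dioate | C=C1CC[C@@H]2[C@](C)(CCC[C@]2(C)C(=O)OC)[C@H]1CC/C(C)=C/C(=O)OC | intermediate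
30 | methyl (13E)-15-hydroxylabda-8(17),13-dien-19-oate | C=C1CC[C@@H]2[C@](C)(CCC[C@]2(C)C(=O)OC)[C@H]1CC/C(C)=C/CO | intermediate
31 | (13E)-15-hydroxylabda-8(17),13-dien-19-oic acid | C=C1CC[C@@H]2[C@](C)(CCC[C@]2(C)C(=O)O)[C@H]1CC/C(C)=C/CO | intermediate
32 | oleic acid, (9Z)-octadec-9-enoic acid | CCCCCCCC/C=C\CCCCCCCC(=O)O | starting material
33 | oleoyl chloride | CCCCCCCC/C=C\CCCCCCCC(=O)Cl | intermediate
34 | (13E)-15-[(9Z)-octadec-9-enoyloxy]labda-8(17),13-dien-19-oic acid (CNP0287077.1) | C=C1CC[C@@H]2[C@](C)(CCC[C@]2(C)C(=O)O)[C@H]1CC/C(C)=C/COC(=O)CCCCCCC/C=C\CCCCCCCC | target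

**Step count and risks**

Total steps: 21. Longest linear sequence: 20 steps (steps 1–13 and 15–21); step 14 is a one-step branch.

Steps most likely to fail:

1. Step 9. The rearrangement may stall because the C20 methyl is forced inside the boat against C7 and C8, so that the ketene acetal is consumed by β-elimination, C-silylation or ionisation of the allylic C6–O bond before C9–C10 forms. The fallback separates bond formation from ring closure and sets out from 8. Luche reduction (NaBH4, CeCl3, MeOH) would give methyl (1S)-2-(hydroxymethyl)-1,3-dimethylcyclohex-2-ene-1-carboxylate F1. Carbodiimide esterification with the known (3R)-3-(tert-butyldimethylsilyloxy)hex-5-enoic acid would give [(6S)-6-(methoxycarbonyl)-2,6-dimethylcyclohex-1-en-1-yl]methyl (3R)-3-(tert-butyldimethylsilyloxy)hex-5-enoate F2. An acyclic Ireland–Claisen rearrangement (KHMDS, TBSCl, THF/DMPU for the (Z)-ketene acetal; toluene, 80 °C) through an unconstrained chair would form C9–C10 and move the alkene to an exocyclic C5 methylene. This gives 3-(tert-butyldimethylsilyloxy)-2-[3-(methoxycarbonyl)-1,3-dimethyl-2-methylidenecyclohexyl]hex-5-enoic acid F3 with the C4, C8, C9 and C10 configurations of 17; the C10 face then rests on the pseudo-axial C4 ester. Ring-closing metathesis (Grubbs II, toluene, 80 °C) between the C5 methylene and the terminal vinyl group would close ring B and rejoin the route at 17.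

2. Step 6. The hindered, tetrasubstituted enal may react sluggishly with the mild Lewis-acid catalyst, and the catalyst may override the C4 centre only partly, so that facial selectivity at C6 is poor. The fallback uses stoichiometric reagent control and sets out from 8. Brown allylation with (−)-Ipc2B(allyl) would give methyl (1S)-2-[(1S)-1-hydroxybut-3-en-1-yl]-1,3-dimethylcyclohex-2-ene-1-carboxylate F4. Acryloyl chloride/Et3N would give methyl (1S)-2-[(1S)-1-(acryloyloxy)but-3-en-1-yl]-1,3-dimethylcyclohex-2-ene-1-carboxylate F5. Ring-closing metathesis would give methyl (1S)-1,3-dimethyl-2-[(2S)-6-oxo-3,6-dihydro-2H-pyran-2-yl]cyclohex-2-ene-1-carboxylate F6. Alkaline H2O2 should epoxidise the enoate face anti to the C6 substituent to give the trans-epoxy lactone F7 (the tetrasubstituted ring-A alkene is inert to nucleophilic epoxidation). Reductive opening at the α-carbon with PhSeSePh/NaBH4 then delivers the 4,6-trans hydroxy lactone, and the route is rejoined at 13.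

3. Step 7. The transesterification may take the wrong course: the C6 hydroxyl could close a γ-lactone onto the C19 ester, or the acid could ionise the allylic C6–O bond. The fallback activates the acyl group instead of relying on acid catalysis and sets out from 12. Selective saponification of the unhindered C11 ester (LiOH, THF/H2O, 0 °C) would give (3R,5S)-3,5-dihydroxy-5-[(6S)-6-(methoxycarbonyl)-2,6-dimethylcyclohex-1-en-1-yl]pentanoic acid F8. Carbodiimide lactonisation (EDC·HCl, DMAP cat., CH2Cl2, high dilution) of the activated C11 carboxyl, δ-closure being favoured over β-closure, rejoins the route at 13.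

Further compounds

F1 | step 9 | methyl (1S)-2-(hydroxymethyl)-1,3-dimethylcyclohex-2-ene-1-carboxylate | COC(=O)[C@@]1(C)CCCC(C)=C1CO
F2 | step 9 | [(6S)-6-(methoxycarbonyl)-2,6-dimethylcyclohex-1-en-1-yl]methyl (3R)-3-(tert-butyldimethylsilyloxy)hex-5-enoate | COC(=O)[C@@]1(C)CCCC(C)=C1COC(=O)C[C@H](O[Si](C)(C)C(C)(C)C)CC=C
F3 | step 9 | 3-(tert-butyldimethylsilyloxy)-2-[3-(methoxycarbonyl)-1,3-dimethyl-2-methylidenecyclohexyl]hex-5-enoic acid (C4, C8, C9, C10 as in 17) | C=CC[C@@H](O[Si](C)(C)C(C)(C)C)[C@@H](C(=O)O)[C@@]1(C)CCC[C@](C)(C(=O)OC)C1=C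
F4 | step 6 | methyl (1S)-2-[(1S)-1-hydroxybut-3-en-1-yl]-1,3-dimethylcyclohex-2-ene-1-carboxylate | C=CC[C@H](O)C1=C(C)CCC[C@]1(C)C(=O)OC
F5 | step 6 | methyl (1S)-2-[(1S)-1-(acryloyloxy)but-3-en-1-yl]-1,3-dimethylcyclohex-2-ene-1-carboxylate | C=CC[C@H](OC(=O)C=C)C1=C(C)CCC[C@]1(C)C(=O)OC
F6 | step 6 | methyl (1S)-1,3-dimethyl-2-[(2S)-6-oxo-3,6-dihydro-2H-pyran-2-yl]cyclohex-2-ene-1-carboxylate | CC1=C([C@@H]2CC=CC(=O)O2)[C@@](C)(C(=O)OC)CCC1
F7 | step 6 | methyl (1S)-1,3-dimethyl-2-(2-oxo-3,7-dioxabicyclo[4.1.0]heptan-4-yl)cyclohex-2-ene-1-carboxylate (epoxide trans to the ring-A substituent) | CC1=C([C@@H]2C[C@H]3O[C@H]3C(=O)O2)[C@@](C)(C(=O)OC)CCC1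
F8 | step 7 | (3R,5S)-3,5-dihydroxy-5-[(6S)-6-(methoxycarbonyl)-2,6-dimethylcyclohex-1-en-1-yl]pentanoic acid | OC(=O)C[C@H](O)C[C@H](O)C1=C(C)CCC[C@]1(C)C(=O)OC
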